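**Strategy.** Ring C of the flavanone is disconnected at O1–C2 and C4–C4a, which leads back to a simple aryl ester: the 3,5-dihydroxyphenyl (E)-cinnamate 17 of the complete dihydrobenzofuran acid. In one pot a photo-Fries acyl shift (ester O to ring carbon) gives the 2',4',6'-trihydroxychalcone, which chalcone isomerase, an intramolecular lyase, cyclises at once to the (2S)-flavanone. The step exploits the threefold symmetry of phloroglucinol ring A: C4a lies between two equivalent oxygen-bearing carbons (C8a with O1, C5 with its hydroxyl), so every migration terminus and either flanking hydroxyl give the same ring C. The dihydrobenzofuran is built by enantioselective dirhodium carbenoid C–H insertion.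

Key step: step 11

Remark: Rh2(S-PTTL)4 is assumed to deliver the (2R) benzylic centre in step 5, as in related insertions of aryldiazoacetates into aryl benzyl ethers; if the sense proves opposite, Rh2(R-PTTL)4 is used instead.

**Step 1**
Reactants: 1 5-iodovanillin
Product: 2 3,4-dihydroxy-5-iodobenzaldehyde
Conditions: AlCl3, pyridine, CH2Cl2, reflux; aqueous work-up
Reagents that add atoms: none
Why: Chelation-assisted Lewis-acid cleavage of the guaiacol methyl ether (AlCl3–pyridine O-demethylation) should free the catechol without touching the aryl iodide or the aldehyde.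

**Step 2**
Reactants: 3 4-(benzyloxy)-3-methoxybenzyl alcohol
Product: 4 4-(benzyloxy)-3-methoxybenzyl chloride
Conditions: SOCl2, CH2Cl2, 0 °C to rt
Reagents that add atoms: thionyl chloride, O=S(Cl)Cl
Why: Deoxychlorination of an electron-rich benzylic alcohol with thionyl chloride should give the benzylic chloride cleanly.

**Step 3**
Reactants: 2 3,4-dihydroxy-5-iodobenzaldehyde; 4 4-(benzyloxy)-3-methoxybenzyl chloride (2.2 equiv)
Product: 5 3,4-bis{[4-(benzyloxy)-3-methoxybenzyl]oxy}-5-iodobenzaldehyde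
Conditions: K2CO3, DMF, 60 °C, under N2
Reagents that add atoms: none
Why: Double Williamson etherification puts the same benzylic arm on both catechol oxygens, so no regioselectivity between the phenols is needed; the arm on O-4 is the later C–H insertion site and the arm on O-3 serves as a hydrogenolysable protecting group.

**Step 4**
Reactants: 5 3,4-bis{[4-(benzyloxy)-3-methoxybenzyl]oxy}-5-iodobenzaldehyde; 6 ethyl diazoacetate
Product: 7 ethyl 2-(2,3-bis{[4-(benzyloxy)-3-methoxybenzyl]oxy}-5-formylphenyl)-2-diazoacetate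
Conditions: Pd(PPh3)4 (5 mol %), Ag2CO3 (0.5 equiv), Et3N, toluene, rt
Reagents that add atoms: none
Why: Palladium-catalysed cross-coupling of an aryl iodide with ethyl diazoacetate (arylation of the diazo carbon with the diazo group retained) should install the donor/acceptor carbene precursor in one step under mild, non-nucleophilic conditions that the aldehyde tolerates.

**Step 5**
Reactants: 7 ethyl 2-(2,3-bis{[4-(benzyloxy)-3-methoxybenzyl]oxy}-5-formylphenyl)-2-diazoacetate
Product: 8 ethyl (2R,3S)-2-[4-(benzyloxy)-3-methoxyphenyl]-7-{[4-(benzyloxy)-3-methoxybenzyl]oxy}-5-formyl-2,3-dihydro-1-benzofuran-3-carboxylate (cis)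
Conditions: Rh2(S-PTTL)4 [dirhodium tetrakis(N-phthaloyl-(S)-tert-leucinate)] (1 mol %), toluene, −60 °C
Reagents that add atoms: none
Why: Enantioselective intramolecular 1,5 C–H insertion of the donor/acceptor dirhodium carbenoid into the ortho benzylic ether methylene closes the dihydrofuran; the chiral carboxylate ligands select one enantiotopic hydrogen and set C2 as R, and the kinetic product is the cis ester, whose C3 is corrected in step 6.

**Step 6**
Reactants: 8 cis formyl ester
Product: 10 ethyl (2R,3R)-2-[4-(benzyloxy)-3-methoxyphenyl]-7-{[4-(benzyloxy)-3-methoxybenzyl]oxy}-5-(hydroxymethyl)-2,3-dihydro-1-benzofuran-3-carboxylate (trans), via cis-hydroxymethyl ester 9 (not isolated)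
Conditions: NaBH4, EtOH, 0 °C; acetone quench; then NaOEt, EtOH, rt
Reagents that add atoms: none
Why: Chemoselective borohydride reduction of the aldehyde, which also removes the para-acyl activation that would make the ring oxygen a leaving group, is followed by ethoxide-mediated epimerisation of the ester α-carbon under thermodynamic control to the trans ester, with C2 untouched.

**Step 7**
Reactants: 10 trans hydroxymethyl ester
Product: 11 [(2R,3S)-2-[4-(benzyloxy)-3-methoxyphenyl]-7-{[4-(benzyloxy)-3-methoxybenzyl]oxy}-2,3-dihydro-1-benzofuran-3,5-diyl]dimethanol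
Conditions: LiAlH4, THF, 0 °C
Reagents that add atoms: none
Why: Hydride reduction of the ethyl ester to the primary alcohol should proceed without affecting either stereocentre or the benzylic ethers.

**Step 8**
Reactants: 11 diol
Product: 12 (2R,3S)-2-[4-(benzyloxy)-3-methoxyphenyl]-7-{[4-(benzyloxy)-3-methoxybenzyl]oxy}-3-(hydroxymethyl)-2,3-dihydro-1-benzofuran-5-carbaldehyde
Conditions: MnO2 (activated, excess), CH2Cl2, rt
Reagents that add atoms: none
Why: MnO2 oxidation is selective for the benzylic alcohol and should leave the non-activated primary alcohol on C3 untouched.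

**Step 9**
Reactants: 12 protected aldehyde
Product: 13 (2R,3S)-7-hydroxy-2-(4-hydroxy-3-methoxyphenyl)-3-(hydroxymethyl)-2,3-dihydro-1-benzofuran-5-carbaldehyde
Conditions: H2 (1 atm), Pd/C, EtOAc–THF, rt, stopped at complete debenzylation
Reagents that add atoms: none
Why: Heterogeneous hydrogenolysis should cleave the two O-benzyl groups and then the unmasked 4-hydroxybenzyl aryl ether on O-7, under mild conditions that spare the cyclic secondary benzylic ether and the electron-rich aryl aldehyde.

**Step 10**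
Reactants: 13 triol aldehyde; 14 phloroglucinol (4 equiv); 15 ketenylidenetriphenylphosphorane (1.1 equiv)
Product: 17 3,5-dihydroxyphenyl (E)-3-[(2R,3S)-7-hydroxy-2-(4-hydroxy-3-methoxyphenyl)-3-(hydroxymethyl)-2,3-dihydro-1-benzofuran-5-yl]prop-2-enoate, via ester ylide 16 (not isolated)
Conditions: 14 and 15, THF, 60 °C; then 13, THF–toluene, 70 °C
Reagents that add atoms: none
Why: Addition of one phloroglucinol hydroxyl across the ketenylidene ylide gives an ester-stabilised phosphorane, whose Wittig olefination of the aldehyde should give the (E)-cinnamate aryl ester; stabilised ylides tolerate the free phenols and the alcohol.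

**Step 11**
Reactants: 17 3,5-dihydroxyphenyl cinnamate ester
Product: 19 silyhermin B, via chalcone 18 (not isolated)
Conditions: hν (310 nm LED), chalcone isomerase (recombinant, Medicago sativa, added in portions), argon-sparged 50 mM phosphate buffer pH 6.8 / DMSO (9:1), 25 °C
Reagents that add atoms: none
Why: Excitation of the aryl cinnamate homolyses the ArO–C(=O) bond, and in-cage recombination of the cinnamoyl radical at a ring carbon of the phloroglucinoxyl radical followed by tautomerisation forms the C4–C4a bond and gives chalcone 18, whose 2'-phenoxide then adds to the enone β-carbon in the enzyme active site to form the O1–C2 bond. The closest known reaction types are the photo-Fries rearrangement of hydroxyphenyl cinnamates to 2'-hydroxychalcones and the chalcone isomerase cyclisation of 2',4',6'-trihydroxychalcones to (2S)-5,7-dihydroxyflavanones. Ring C is the only ring closed, by a 6-endo-trig oxa-Michael addition, since the acyl shift itself closes no ring. C2 is set as S by the enzyme, which binds the enone and delivers the phenoxide to one face, while the two existing stereocentres are not involved. Regioselectivity needs no control because every free carbon of the phloroglucinol ester lies between two oxygens, so ortho and para migration converge on the same 2,4,6-trioxygenated ketone and either flanking hydroxyl can close the ring. Chemoselectivity should come from irradiating only the cinnamoyl ester band beyond the absorption of the other arenes and of the protein, and facial selectivity from the enzymatic rate at pH 6.8 far exceeding spontaneous cyclisation, the enzyme also removing the strongly absorbing chalcone as it forms.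

**Compound list**
1 | 5-iodovanillin (4-hydroxy-3-iodo-5-methoxybenzaldehyde) | COc1cc(C=O)cc(I)c1O | starting material
2 | 3,4-dihydroxy-5-iodobenzaldehyde | O=Cc1cc(O)c(O)c(I)c1 | intermediate
3 | 4-(benzyloxy)-3-methoxybenzyl alcohol | COc1cc(CO)ccc1OCc1ccccc1 | starting material
4 | 4-(benzyloxy)-3-methoxybenzyl chloride | COc1cc(CCl)ccc1OCc1ccccc1 | intermediate
5 | 3,4-bis{[4-(benzyloxy)-3-methoxybenzyl]oxy}-5-iodobenzaldehyde | COc1cc(COc2cc(C=O)cc(I)c2OCc2ccc(OCc3ccccc3)c(OC)c2)ccc1OCc1ccccc1 | intermediate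
6 | ethyl diazoacetate | CCOC(=O)C=[N+]=[N-] | starting material
7 | ethyl 2-(2,3-bis{[4-(benzyloxy)-3-methoxybenzyl]oxy}-5-formylphenyl)-2-diazoacetate | CCOC(=O)C(=[N+]=[N-])c1cc(C=O)cc(OCc2ccc(OCc3ccccc3)c(OC)c2)c1OCc1ccc(OCc2ccccc2)c(OC)c1 | intermediate
8 | ethyl (2R,3S)-2-[4-(benzyloxy)-3-methoxyphenyl]-7-{[4-(benzyloxy)-3-methoxybenzyl]oxy}-5-formyl-2,3-dihydro-1-benzofuran-3-carboxylate (cis) | COc1cc([C@@H]2Oc3c(OCc4ccc(OCc5ccccc5)c(OC)c4)cc(C=O)cc3[C@@H]2C(=O)OCC)ccc1OCc1ccccc1 | intermediate
9 | ethyl (2R,3S)-2-[4-(benzyloxy)-3-methoxyphenyl]-7-{[4-(benzyloxy)-3-methoxybenzyl]oxy}-5-(hydroxymethyl)-2,3-dihydro-1-benzofuran-3-carboxylate (cis) | COc1cc([C@@H]2Oc3c(OCc4ccc(OCc5ccccc5)c(OC)c4)cc(CO)cc3[C@@H]2C(=O)OCC)ccc1OCc1ccccc1 | intermediate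
10 | ethyl (2R,3R)-2-[4-(benzyloxy)-3-methoxyphenyl]-7-{[4-(benzyloxy)-3-methoxybenzyl]oxy}-5-(hydroxymethyl)-2,3-dihydro-1-benzofuran-3-carboxylate (trans) | COc1cc([C@@H]2Oc3c(OCc4ccc(OCc5ccccc5)c(OC)c4)cc(CO)cc3[C@H]2C(=O)OCC)ccc1OCc1ccccc1 | intermediate
11 | [(2R,3S)-2-[4-(benzyloxy)-3-methoxyphenyl]-7-{[4-(benzyloxy)-3-methoxybenzyl]oxy}-2,3-dihydro-1-benzofuran-3,5-diyl]dimethanol | COc1cc([C@@H]2Oc3c(OCc4ccc(OCc5ccccc5)c(OC)c4)cc(CO)cc3[C@H]2CO)ccc1OCc1ccccc1 | intermediate
12 | (2R,3S)-2-[4-(benzyloxy)-3-methoxyphenyl]-7-{[4-(benzyloxy)-3-methoxybenzyl]oxy}-3-(hydroxymethyl)-2,3-dihydro-1-benzofuran-5-carbaldehyde | COc1cc([C@@H]2Oc3c(OCc4ccc(OCc5ccccc5)c(OC)c4)cc(C=O)cc3[C@H]2CO)ccc1OCc1ccccc1 | intermediate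
13 | (2R,3S)-7-hydroxy-2-(4-hydroxy-3-methoxyphenyl)-3-(hydroxymethyl)-2,3-dihydro-1-benzofuran-5-carbaldehyde | COc1cc([C@@H]2Oc3c(O)cc(C=O)cc3[C@H]2CO)ccc1O | intermediate
14 | phloroglucinol (benzene-1,3,5-triol) | Oc1cc(O)cc(O)c1 | starting material
15 | ketenylidenetriphenylphosphorane | O=C=C=P(c1ccccc1)(c1ccccc1)c1ccccc1 | starting material
16 | 3,5-dihydroxyphenyl (triphenylphosphoranylidene)acetate | O=C(C=P(c1ccccc1)(c1ccccc1)c1ccccc1)Oc1cc(O)cc(O)c1 | intermediate
17 | 3,5-dihydroxyphenyl (E)-3-[(2R,3S)-7-hydroxy-2-(4-hydroxy-3-methoxyphenyl)-3-(hydroxymethyl)-2,3-dihydro-1-benzofuran-5-yl]prop-2-enoate | COc1cc([C@@H]2Oc3c(O)cc(/C=C/C(=O)Oc4cc(O)cc(O)c4)cc3[C@H]2CO)ccc1O | intermediate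
18 | (E)-3-[(2R,3S)-7-hydroxy-2-(4-hydroxy-3-methoxyphenyl)-3-(hydroxymethyl)-2,3-dihydro-1-benzofuran-5-yl]-1-(2,4,6-trihydroxyphenyl)prop-2-en-1-one | COc1cc([C@@H]2Oc3c(O)cc(/C=C/C(=O)c4c(O)cc(O)cc4O)cc3[C@H]2CO)ccc1O | intermediate
19 | silyhermin B, (2S)-5,7-dihydroxy-2-[(2R,3S)-7-hydroxy-2-(4-hydroxy-3-methoxyphenyl)-3-(hydroxymethyl)-2,3-dihydro-1-benzofuran-5-yl]-2,3-dihydro-4H-chromen-4-one | COc1cc([C@@H]2Oc3c(O)cc([C@@H]4CC(=O)c5c(O)cc(O)cc5O4)cc3[C@H]2CO)ccc1O | target

**Step count.** Total: 11 steps. Longest linear sequence: 10 steps (steps 1 and 3 to 11; step 2 prepares the side arm).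

**Steps most likely to fail**

1. Step 11. The excited cinnamoyl ester may relax mainly by E/Z isomerisation, so that the acyl shift is slow and photodegradation of the polyphenol competes. The enzyme may also bind the bulky ring-B substituent poorly, so that spontaneous cyclisation erodes facial selectivity at C2. The fallback uses known chemistry, sets out from aldehyde 12 and comes back at 19. Aldehyde 12 is condensed (piperidine/AcOH cat., toluene, molecular sieves) with tert-butyl 3-[2,4-bis(benzyloxy)-6-hydroxyphenyl]-3-oxopropanoate F1, itself made from commercial 2',4'-bis(benzyloxy)-6'-hydroxyacetophenone by C-acylation of its dianion with di-tert-butyl dicarbonate (LiHMDS, THF). This Knoevenagel condensation should give the alkylidene β-ketoester F2. A cinchona-derived bifunctional tertiary-amine thiourea, of the pseudoenantiomeric series that leads to 2S (10 mol %, toluene, −25 °C), should then close ring C by asymmetric oxa-Michael addition to the tert-butyl flavanone-3-carboxylate F3. Acid-mediated ester cleavage and decarboxylation (TsOH, toluene, 80 °C) should give the benzyl-protected (2S)-flavanone F4, and hydrogenolysis (H2, Pd/C, EtOAc) should give 19.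

2. Step 10. Phloroglucinol may add to the ketenylidene ylide through carbon or twice, and proton transfer from the phenols may slow the olefination of the electron-rich aldehyde. The fallback sets out from 13 and comes back at 17. Phloroglucinol is heated with Meldrum's acid (toluene, 90 °C) to give the malonic half ester 3-(3,5-dihydroxyphenoxy)-3-oxopropanoic acid F5. A decarboxylative Knoevenagel–Doebner condensation of F5 with 13 (pyridine, catalytic piperidinium acetate, 50 °C) should give the (E)-aryl cinnamate 17 directly.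

3. Step 4. Oxidative addition and carbene transfer may be slow at the hindered, electron-rich ortho-alkoxy aryl iodide, and the diazo ester may decompose before coupling. The fallback sets out from 5 and comes back at 7. Iodide 5 is converted into its 1,3-dioxolane F6 (ethylene glycol, TsOH cat., toluene, Dean–Stark). Palladium-catalysed Negishi-type α-arylation with the Reformatsky reagent BrZnCH2CO2Et (Pd(dba)2, P(t-Bu)3, THF, rt) should give the arylacetate acetal F7. Acetal hydrolysis (aqueous HCl, THF) should give the formyl arylacetate F8, and Regitz diazo transfer (4-acetamidobenzenesulfonyl azide, DBU, MeCN) should return 7.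

**Further compounds**
F1 | step 11 | tert-butyl 3-[2,4-bis(benzyloxy)-6-hydroxyphenyl]-3-oxopropanoate | CC(C)(C)OC(=O)CC(=O)c1c(O)cc(OCc2ccccc2)cc1OCc1ccccc1
F2 | step 11 | tert-butyl 2-[2,4-bis(benzyloxy)-6-hydroxybenzoyl]-3-[(2R,3S)-2-[4-(benzyloxy)-3-methoxyphenyl]-7-{[4-(benzyloxy)-3-methoxybenzyl]oxy}-3-(hydroxymethyl)-2,3-dihydro-1-benzofuran-5-yl]prop-2-enoate | COc1cc([C@@H]2Oc3c(OCc4ccc(OCc5ccccc5)c(OC)c4)cc(C=C(C(=O)OC(C)(C)C)C(=O)c4c(O)cc(OCc5ccccc5)cc4OCc4ccccc4)cc3[C@H]2CO)ccc1OCc1ccccc1
F3 | step 11 | tert-butyl (2S)-5,7-bis(benzyloxy)-2-[(2R,3S)-2-[4-(benzyloxy)-3-methoxyphenyl]-7-{[4-(benzyloxy)-3-methoxybenzyl]oxy}-3-(hydroxymethyl)-2,3-dihydro-1-benzofuran-5-yl]-4-oxochromane-3-carboxylate | COc1cc([C@@H]2Oc3c(OCc4ccc(OCc5ccccc5)c(OC)c4)cc([C@@H]4C(C(=O)OC(C)(C)C)C(=O)c5c(OCc6ccccc6)cc(OCc6ccccc6)cc5O4)cc3[C@H]2CO)ccc1OCc1ccccc1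
F4 | step 11 | (2S)-5,7-bis(benzyloxy)-2-[(2R,3S)-2-[4-(benzyloxy)-3-methoxyphenyl]-7-{[4-(benzyloxy)-3-methoxybenzyl]oxy}-3-(hydroxymethyl)-2,3-dihydro-1-benzofuran-5-yl]chroman-4-one | COc1cc([C@@H]2Oc3c(OCc4ccc(OCc5ccccc5)c(OC)c4)cc([C@@H]4CC(=O)c5c(OCc6ccccc6)cc(OCc6ccccc6)cc5O4)cc3[C@H]2CO)ccc1OCc1ccccc1
F5 | step 10 | 3-(3,5-dihydroxyphenoxy)-3-oxopropanoic acid | OC(=O)CC(=O)Oc1cc(O)cc(O)c1
F6 | step 4 | 2-(3,4-bis{[4-(benzyloxy)-3-methoxybenzyl]oxy}-5-iodophenyl)-1,3-dioxolane | COc1cc(COc2cc(C3OCCO3)cc(I)c2OCc2ccc(OCc3ccccc3)c(OC)c2)ccc1OCc1ccccc1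
F7 | step 4 | ethyl 2-[2,3-bis{[4-(benzyloxy)-3-methoxybenzyl]oxy}-5-(1,3-dioxolan-2-yl)phenyl]acetate | CCOC(=O)Cc1cc(C2OCCO2)cc(OCc2ccc(OCc3ccccc3)c(OC)c2)c1OCc1ccc(OCc2ccccc2)c(OC)c1
F8 | step 4 | ethyl 2-(2,3-bis{[4-(benzyloxy)-3-methoxybenzyl]oxy}-5-formylphenyl)acetate | CCOC(=O)Cc1cc(C=O)cc(OCc2ccc(OCc3ccccc3)c(OC)c2)c1OCc1ccc(OCc2ccccc2)c(OC)c1
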